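The 14-membered lactone is closed late at C11–C12 (lactone numbering, C1 = ring carbonyl), after the ester has been set. C12 is the ring methylene between the C11 carbinol and C13, the carbon that carries the ring oxygen: a C12 carbanion would expel the C1 carboxylate, a C12 radical does not. The key step therefore joins a C11 acyl nickel species (from an S-2-pyridyl thioester) to the C12 radical (from a primary halide) in an intramolecular nickel-catalysed reductive coupling that gives the macrocyclic C11 ketone; 1,3-syn reduction then sets C11. The seco compound comes from a Mitsunobu union (inversion at C13) of a skipped-triene acid and a bromohydrin.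

Key step: step 18

Remark: lactone numbering is used throughout (C1 ring carbonyl, C13 ring carbon bearing the ring oxygen, C14–C24 side chain, C3′/C3″ the carboxymethyl carbons). Compounds 3–7 are racemic at a centre that is erased in step 6.

Step 1
Reactants: 1 methyl acetoacetate; 2 acrolein
Product: 3 methyl 5-hydroxy-3-oxohept-6-enoate (racemic)
Conditions: NaH, then n-BuLi, THF, 0 °C; 2, −78 °C; aq. HCl
Reagents that add atoms: none
Why: The γ-carbon of the acetoacetate dianion adds 1,2 to acrolein (aldol addition), giving C1–C7 of the target in one step.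

Step 2
Reactants: 3
Product: 4 methyl 5-[(tert-butyldimethylsilyl)oxy]-3-oxohept-6-enoate
Conditions: TBSCl, imidazole, DMF, 0 °C to rt
Reagents that add atoms: tert-butyldimethylsilyl chloride, CC(C)(C)[Si](C)(C)Cl
Why: Silylation blocks the allylic hydroxyl so that it is not triflated in step 3 and is not ionised by palladium in step 4.

Step 3
Reactants: 4
Product: 5 methyl (2E)-5-[(tert-butyldimethylsilyl)oxy]-3-{[(trifluoromethyl)sulfonyl]oxy}hepta-2,6-dienoate
Conditions: Tf2O, aq. Me4NOH, hexanes, 5 °C
Reagents that add atoms: trifluoromethanesulfonic anhydride, O=S(=O)(OS(=O)(=O)C(F)(F)F)C(F)(F)F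
Why: With the non-chelating tetramethylammonium counter-ion the β-keto ester enolate is triflated in its extended form, which should give the (E)-enol triflate (triflate trans to the ester) that later places C4 cis to C1.

Step 4
Reactants: 5
Product: 6 5-tert-butyl 1-methyl (2E)-3-{2-[(tert-butyldimethylsilyl)oxy]but-3-en-1-yl}pent-2-enedioate
Conditions: BrZnCH2CO2t-Bu (from tert-butyl bromoacetate and Zn dust, THF), Pd(dba)2 (5 mol %), XPhos, THF, rt
Reagents that add atoms: tert-butyl bromoacetate (as its zinc reagent), BrCC(=O)OC(C)(C)C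
Why: Negishi coupling of the Reformatsky zinc reagent with the vinyl triflate proceeds with retention of alkene geometry, so the carboxymethyl arm enters trans to C1, and the allylic silyl ether is inert to zerovalent palladium.

Step 5
Reactants: 6
Product: 7 tert-butyl 2-(2-ethenyl-6-oxo-3,6-dihydro-2H-pyran-4-yl)acetate
Conditions: aq. HF (48 %), MeCN, 0 °C to rt
Reagents that add atoms: none
Why: Acidic desilylation frees the C5 hydroxyl, which lies cis to the methyl ester across C2=C3 and lactonises; the ring locks the C2=C3 geometry and turns C5–O into an allylic carboxylate.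

Step 6
Reactants: 7; 8 tert-butyl(but-3-yn-1-yloxy)dimethylsilane
Product: 10 (2E,5E,8E)-3-(2-tert-butoxy-2-oxoethyl)-11-[(tert-butyldimethylsilyl)oxy]-9-methylundeca-2,5,8-trienoic acid, via alkenylalane 9 (not isolated)
Conditions: 8, Me3Al, Cp2ZrCl2 (20 mol %), CH2Cl2, 0 °C to rt; then 7, Pd(PPh3)4 (5 mol %), THF, rt; dilute aq. HCl
Reagents that add atoms: trimethylaluminium, C[Al](C)C
Why: Negishi carboalumination (syn) gives the (E)-alkenylalane, which under zerovalent palladium catalysis couples with the π-allyl complex formed by ionisation of the vinyl lactone (alkenyl–allyl Negishi-type coupling) at the unsubstituted terminus C7, so that the (5E)-alkene, the (8E)-alkene and the free C1 acid should arise in one operation.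

Step 7
Reactants: 11 (S)-epichlorohydrin
Product: 13 (2S)-2-nonyloxirane, via chlorohydrin 12 (not isolated)
Conditions: n-C8H17MgBr, CuI (10 mol %), THF, −40 °C; then NaOH, rt
Reagents that add atoms: octylmagnesium bromide, CCCCCCCC[Mg]Br
Why: Cu-catalysed Grignard opening at the epoxide CH2 and base-induced closure of the chlorohydrin are both SN2 steps at non-stereogenic carbons, so the centre of (S)-epichlorohydrin becomes C15 unchanged.

Step 8
Reactants: 13
Product: 14 (4S)-tridec-1-en-4-ol
Conditions: vinylmagnesium bromide, CuI (10 mol %), THF, −30 °C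
Reagents that add atoms: vinylmagnesium bromide, C=C[Mg]Br
Why: Cu-catalysed Grignard opening of the terminal epoxide at its CH2 carbon gives the homoallylic alcohol with C15 retained.

Step 9
Reactants: 14
Product: 15 tert-butyl (4S)-tridec-1-en-4-yl carbonate
Conditions: Boc2O, DMAP (cat.), MeCN, rt
Reagents that add atoms: di-tert-butyl dicarbonate, CC(C)(C)OC(=O)OC(=O)OC(C)(C)C
Why: Carbonate formation installs the internal oxygen nucleophile for the iodocarbonate cyclisation.

Step 10
Reactants: 15
Product: 16 (4S,6S)-4-(iodomethyl)-6-nonyl-1,3-dioxan-2-one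
Conditions: IBr, toluene, −85 °C
Reagents that add atoms: iodine monobromide, IBr
Why: In the iodocarbonate cyclisation the carbonate carbonyl opens the iodonium ion in a chair-like 6-exo closure with both substituents equatorial, which should set C13 syn to C15, and the tert-butyl group is lost as its bromide.

Step 11
Reactants: 16
Product: 17 (2S)-1-[(2S)-oxiran-2-yl]undecan-2-ol
Conditions: K2CO3, MeOH, rt
Reagents that add atoms: none
Why: Methanolysis of the cyclic carbonate frees both oxygens and the C13 alkoxide displaces iodide (intramolecular Williamson reaction), leaving O15–H as the only free hydroxyl.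

Step 12
Reactants: 17
Product: 18 (2S)-2-{(2S)-2-[(tert-butyldimethylsilyl)oxy]undecyl}oxirane
Conditions: TBSCl, imidazole, DMF, rt
Reagents that add atoms: tert-butyldimethylsilyl chloride, CC(C)(C)[Si](C)(C)Cl
Why: Silylation of the single free hydroxyl protects O15 until the last step.

Step 13
Reactants: 18
Product: 19 (2S,4S)-1-bromo-4-[(tert-butyldimethylsilyl)oxy]tridecan-2-ol
Conditions: LiBr, AcOH, THF, rt
Reagents that add atoms: lithium bromide, [Li+].[Br-]
Why: SN2 opening of the terminal epoxide by bromide at C12 under mildly acidic conditions gives the bromohydrin with O13–H as the only free hydroxyl and C13 untouched.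

Step 14
Reactants: 10; 19
Product: 20 (2R,4S)-1-bromo-4-[(tert-butyldimethylsilyl)oxy]tridecan-2-yl ester of acid 10
Conditions: PPh3, DIAD, toluene, 0 °C
Reagents that add atoms: none
Why: In the Mitsunobu esterification the carboxylate of 10 displaces the activated C13 hydroxyl with inversion, turning the 13,15-syn alcohol into the (13R) ester, and the isomerisation-prone acid is never converted into an acylating agent.

Step 15
Reactants: 20
Product: 21 C11 primary alcohol (20 without the silyl group on O11)
Conditions: HF·pyridine, pyridine, THF, 0 °C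
Reagents that add atoms: none
Why: Buffered HF·pyridine should remove the primary silyl ether much faster than the hindered secondary one at C15.

Step 16
Reactants: 21
Product: 22 C11 carboxylic acid (CH2OH of 21 oxidised to CO2H)
Conditions: TEMPO (cat.), PhI(OAc)2, MeCN/pH 7 buffer, rt
Reagents that add atoms: water, O
Why: The oxoammonium (TEMPO) oxidation takes the primary alcohol through the aldehyde hydrate to the acid and should leave the alkenes, the bromide and the secondary silyl ether untouched.

Step 17
Reactants: 22
Product: 23 S-2-pyridyl thioester of acid 22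
Conditions: 2,2′-dipyridyl disulfide, PPh3, CH2Cl2, rt
Reagents that add atoms: 2,2′-dipyridyl disulfide, c1ccc(SSc2ccccn2)nc1
Why: Redox thioesterification with PPh3 and the disulfide activates the C11 carboxyl under neutral conditions as the acyl partner for nickel.

Step 18
Reactants: 23
Product: 25 macrocyclic C11 ketone (14-membered lactone with C15–OTBS and the tert-butyl ester), via seco iodide 24 (not isolated)
Conditions: NiCl2(dme) (30 mol %), 4,4′-di-tert-butyl-2,2′-bipyridine (33 mol %), Mn powder, NaI, DMA, rt, 23 added over 12 h by syringe pump (final 2 mM)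
Reagents that add atoms: none
Why: Bromide–iodide exchange gives 24; zerovalent nickel inserts into the C(acyl)–S bond of the thioester, the C12 radical formed by halogen abstraction is captured by the acyl nickel species, and reductive elimination from trivalent nickel forms the C11–C12 bond while Mn returns nickel to its low-valent state. The closest known reaction type is the Ni-catalysed reductive acyl–alkyl cross-electrophile coupling of S-2-pyridyl thioesters with primary alkyl iodides, run here intramolecularly. The 14-membered lactone ring is closed end to end between the C11 acyl carbon and the C12 methylene under pseudo-high dilution, helped by the three E-alkenes and the ester that already stiffen the chain. No stereocentre is formed, and C13 and C15 are not touched. The step needs C–C bond formation at C12 without loss of the β-acyloxy group: the C12 radical and the short-lived alkyl acyl nickel intermediate should not expel the C1 carboxylate, as a C12 organozinc, organochromium or organosamarium species would. It also needs ring closure to win over oligomerisation (slow addition) and over decarbonylation of the β,γ-unsaturated acyl nickel species (room temperature or below).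

Step 19
Reactants: 25
Product: 26 (11S)-alcohol (protected target: C15–OTBS, tert-butyl ester)
Conditions: Zn(BH4)2, Et2O/CH2Cl2, −40 °C; aq. NH4Cl
Reagents that add atoms: none
Why: Chelation of divalent zinc between the C11 carbonyl and O13 with external hydride attack, and the polar 1,3-induction model alike, predict the 11,13-syn (11S) alcohol, and Zn(BH4)2 leaves esters, lactone and alkenes intact.

Step 20
Reactants: 26
Product: 28 target acid CNP0213378.2, via silyl ester 27 (not isolated)
Conditions: TMSOTf, 2,6-lutidine, CH2Cl2, 0 °C; then HF·pyridine, THF, 0 °C to rt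
Reagents that add atoms: none
Why: TMSOTf/2,6-lutidine converts the tert-butyl ester into the silyl ester with loss of isobutene (and silylates O11), and HF·pyridine then removes all silyl groups under non-basic conditions that should avoid acyl migration to O11 or O15.

Compound list
1 | methyl acetoacetate | COC(=O)CC(C)=O | starting material
2 | acrolein | C=CC=O | starting material
3 | methyl 5-hydroxy-3-oxohept-6-enoate (racemic) | COC(=O)CC(=O)CC(O)C=C | intermediate
4 | methyl 5-[(tert-butyldimethylsilyl)oxy]-3-oxohept-6-enoate (racemic) | COC(=O)CC(=O)CC(O[Si](C)(C)C(C)(C)C)C=C | intermediate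
5 | methyl (2E)-5-[(tert-butyldimethylsilyl)oxy]-3-{[(trifluoromethyl)sulfonyl]oxy}hepta-2,6-dienoate (racemic) | COC(=O)/C=C(/OS(=O)(=O)C(F)(F)F)CC(O[Si](C)(C)C(C)(C)C)C=C | intermediate
6 | 5-tert-butyl 1-methyl (2E)-3-{2-[(tert-butyldimethylsilyl)oxy]but-3-en-1-yl}pent-2-enedioate (racemic) | COC(=O)/C=C(/CC(=O)OC(C)(C)C)CC(O[Si](C)(C)C(C)(C)C)C=C | intermediate
7 | tert-butyl 2-(2-ethenyl-6-oxo-3,6-dihydro-2H-pyran-4-yl)acetate (racemic) | C=CC1CC(CC(=O)OC(C)(C)C)=CC(=O)O1 | intermediate
8 | tert-butyl(but-3-yn-1-yloxy)dimethylsilane | C#CCCO[Si](C)(C)C(C)(C)C | starting material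
9 | {(1E)-4-[(tert-butyldimethylsilyl)oxy]-2-methylbut-1-en-1-yl}dimethylalumane | C[Al](C)/C=C(\C)CCO[Si](C)(C)C(C)(C)C | intermediate
10 | (2E,5E,8E)-3-(2-tert-butoxy-2-oxoethyl)-11-[(tert-butyldimethylsilyl)oxy]-9-methylundeca-2,5,8-trienoic acid | OC(=O)/C=C(/CC(=O)OC(C)(C)C)C/C=C/C/C=C(\C)CCO[Si](C)(C)C(C)(C)C | intermediate
11 | (S)-epichlorohydrin, (2S)-2-(chloromethyl)oxirane | ClC[C@@H]1CO1 | starting material
12 | (2S)-1-chloroundecan-2-ol | CCCCCCCCC[C@H](O)CCl | intermediate
13 | (2S)-2-nonyloxirane | CCCCCCCCC[C@H]1CO1 | intermediate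
14 | (4S)-tridec-1-en-4-ol | CCCCCCCCC[C@H](O)CC=C | intermediate
15 | tert-butyl (4S)-tridec-1-en-4-yl carbonate | CCCCCCCCC[C@H](OC(=O)OC(C)(C)C)CC=C | intermediate
16 | (4S,6S)-4-(iodomethyl)-6-nonyl-1,3-dioxan-2-one | CCCCCCCCC[C@H]1C[C@@H](CI)OC(=O)O1 | intermediate
17 | (2S)-1-[(2S)-oxiran-2-yl]undecan-2-ol | CCCCCCCCC[C@H](O)C[C@H]1CO1 | intermediate
18 | (2S)-2-{(2S)-2-[(tert-butyldimethylsilyl)oxy]undecyl}oxirane | CCCCCCCCC[C@H](O[Si](C)(C)C(C)(C)C)C[C@H]1CO1 | intermediate
19 | (2S,4S)-1-bromo-4-[(tert-butyldimethylsilyl)oxy]tridecan-2-ol | CCCCCCCCC[C@H](O[Si](C)(C)C(C)(C)C)C[C@H](O)CBr | intermediate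
20 | (2R,4S)-1-bromo-4-[(tert-butyldimethylsilyl)oxy]tridecan-2-yl (2E,5E,8E)-3-(2-tert-butoxy-2-oxoethyl)-11-[(tert-butyldimethylsilyl)oxy]-9-methylundeca-2,5,8-trienoate | CCCCCCCCC[C@H](O[Si](C)(C)C(C)(C)C)C[C@H](CBr)OC(=O)/C=C(/CC(=O)OC(C)(C)C)C/C=C/C/C=C(\C)CCO[Si](C)(C)C(C)(C)C | intermediate
21 | the same ester with free C11 hydroxyl (11-hydroxy trienoate) | CCCCCCCCC[C@H](O[Si](C)(C)C(C)(C)C)C[C@H](CBr)OC(=O)/C=C(/CC(=O)OC(C)(C)C)C/C=C/C/C=C(\C)CCO | intermediate
22 | the same ester with C11 as carboxylic acid | CCCCCCCCC[C@H](O[Si](C)(C)C(C)(C)C)C[C@H](CBr)OC(=O)/C=C(/CC(=O)OC(C)(C)C)C/C=C/C/C=C(\C)CC(=O)O | intermediate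
23 | S-2-pyridyl thioester of 22 (seco bromide) | CCCCCCCCC[C@H](O[Si](C)(C)C(C)(C)C)C[C@H](CBr)OC(=O)/C=C(/CC(=O)OC(C)(C)C)C/C=C/C/C=C(\C)CC(=O)Sc1ccccn1 | intermediate
24 | seco iodide (23 with iodine at C12) | CCCCCCCCC[C@H](O[Si](C)(C)C(C)(C)C)C[C@H](CI)OC(=O)/C=C(/CC(=O)OC(C)(C)C)C/C=C/C/C=C(\C)CC(=O)Sc1ccccn1 | intermediate
25 | macrocyclic C11 ketone: (13R)-14-membered lactone, (2E,5E,8E), C15–OTBS (S), tert-butyl ester at C3″ | CCCCCCCCC[C@H](O[Si](C)(C)C(C)(C)C)C[C@@H]1CC(=O)C/C(C)=C/C/C=C/C/C(CC(=O)OC(C)(C)C)=C\C(=O)O1 | intermediate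
26 | (11S,13R)-alcohol: protected target with C15–OTBS and tert-butyl ester | CCCCCCCCC[C@H](O[Si](C)(C)C(C)(C)C)C[C@@H]1C[C@@H](O)C/C(C)=C/C/C=C/C/C(CC(=O)OC(C)(C)C)=C\C(=O)O1 | intermediate
27 | trimethylsilyl ester of the C3″ acid with O11–SiMe3 and O15–TBS | CCCCCCCCC[C@H](O[Si](C)(C)C(C)(C)C)C[C@@H]1C[C@@H](O[Si](C)(C)C)C/C(C)=C/C/C=C/C/C(CC(=O)O[Si](C)(C)C)=C\C(=O)O1 | intermediate
28 | CNP0213378.2: (11S,13R)-11-hydroxy-13-[(2S)-2-hydroxyundecyl]-9-methyl 14-membered (2E,5E,8E)-trienolide with carboxymethyl at C3 | CCCCCCCCC[C@H](O)C[C@@H]1C[C@@H](O)C/C(C)=C/C/C=C/C/C(CC(=O)O)=C\C(=O)O1 | target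

Total step count: 20. Longest linear sequence: 14 steps (steps 7–20 from (S)-epichlorohydrin); the acid branch (steps 1–6) joins at step 14.

Steps most likely to fail

Step 18. What may go wrong: decarbonylation of the β,γ-unsaturated acyl nickel intermediate, loss of the C1 carboxylate by β-elimination at C12, or oligomerisation instead of ring closure. The fallback sets out from 21 and comes back at 25. Alcohol 21 is oxidised with Dess–Martin periodinane to the aldehyde F1. F1 is then cyclised by the Ni-catalysed reductive coupling of an aldehyde with a primary alkyl bromide in the presence of Et3SiCl (NiBr2(dme), a bioxazoline ligand, Mn, NaI, slow addition). This closes the same C11–C12 bond without an acyl nickel species and should give the macrocyclic triethylsilyl ether F2 as a mixture of C11 epimers. PPTS in MeOH removes the triethylsilyl group to give the alcohol F3 (C11 epimer mixture), and Dess–Martin oxidation of F3 gives ketone 25.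

Step 19. What may go wrong: poor facial selectivity of hydride delivery inside the macrocycle, or acyl migration from O13 to the new O11 alkoxide. The fallback sets out from 25 and comes back at 26. The ketone is reduced without regard to selectivity (NaBH4, CeCl3, MeOH, −78 °C), and the (11R)-alcohol F4 is separated. F4 is inverted by a Mitsunobu reaction with chloroacetic acid (PPh3, DIAD) to the (11S)-chloroacetate F5. Thiourea and NaHCO3 in EtOH cleave F5 to 26 without touching the lactone.

Step 6. What may go wrong: β-hydride loss from the π-allyl palladium intermediate to a conjugated diene acid, or transfer of methyl instead of the alkenyl group. The fallback sets out from 8 and comes back at 10. The same carboalumination of 8 is quenched with iodine to give the vinyl iodide F6. Iodine–lithium exchange (t-BuLi, Et2O, −78 °C) and MgBr2 convert F6 into the alkenylmagnesium bromide F7. With CuBr·SMe2 (10 mol %) at −78 °C, F7 opens lactone 7 by anti SN2′ attack at C7, a copper-catalysed Grignard substitution that involves no π-allyl palladium species, to give acid 10.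

Further compounds
F1 | step 18 | C11 aldehyde corresponding to alcohol 21 | CCCCCCCCC[C@H](O[Si](C)(C)C(C)(C)C)C[C@H](CBr)OC(=O)/C=C(/CC(=O)OC(C)(C)C)C/C=C/C/C=C(\C)CC=O
F2 | step 18 | macrocyclic C11 triethylsilyl ether (C11 epimer mixture) | CCCCCCCCC[C@H](O[Si](C)(C)C(C)(C)C)C[C@@H]1CC(O[Si](CC)(CC)CC)C/C(C)=C/C/C=C/C/C(CC(=O)OC(C)(C)C)=C\C(=O)O1
F3 | step 18 | macrocyclic C11 alcohol (C11 epimer mixture) | CCCCCCCCC[C@H](O[Si](C)(C)C(C)(C)C)C[C@@H]1CC(O)C/C(C)=C/C/C=C/C/C(CC(=O)OC(C)(C)C)=C\C(=O)O1
F4 | step 19 | (11R)-epimer of alcohol 26 | CCCCCCCCC[C@H](O[Si](C)(C)C(C)(C)C)C[C@@H]1C[C@H](O)C/C(C)=C/C/C=C/C/C(CC(=O)OC(C)(C)C)=C\C(=O)O1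
F5 | step 19 | (11S)-chloroacetate of 26 | CCCCCCCCC[C@H](O[Si](C)(C)C(C)(C)C)C[C@@H]1C[C@@H](OC(=O)CCl)C/C(C)=C/C/C=C/C/C(CC(=O)OC(C)(C)C)=C\C(=O)O1
F6 | step 6 | tert-butyl{[(3E)-4-iodo-3-methylbut-3-en-1-yl]oxy}dimethylsilane | I/C=C(\C)CCO[Si](C)(C)C(C)(C)C
F7 | step 6 | {(1E)-4-[(tert-butyldimethylsilyl)oxy]-2-methylbut-1-en-1-yl}magnesium bromide | Br[Mg]/C=C(\C)CCO[Si](C)(C)C(C)(C)C
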